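**Retrosynthetic overview**
1. C3–Br comes from SN2 inversion of the secondary OH of a cis-1,3-diol, itself from OH-directed epoxidation and hydride opening of an allylic alcohol made by CBS reduction of a ring A enone (C3 by reagent control, C1 relayed from C3).
2. The ring A enone comes from a vinylogous ester by Stork–Danheiser MeLi addition and transposition; the (Z)-bromomethylidene comes from a Wittig reaction on the ring B enone of a spiro[5.5]undecadienedione.
3. Ring B (formed second) is closed by intramolecular aldol condensation of a 1,5-keto aldehyde.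
4. The key C6–C11 bond is made by enantioselective intermolecular Michael addition of an α-formyl ketone to methyl vinyl ketone, which creates the spiro quaternary stereocentre.
5. Ring A (first) is bought as dimedone; C7 is added by crossed Claisen condensation with ethyl formate.

Locants: the spiro[5.5]undecane numbering of the target is used for all spiro compounds (C1 carbinol, C3 CHBr, C5 CMe2, C6 spiro, C7=C8, C9 =CHBr).

Assumption: the cupreidine-derived catalyst of step 3 is taken to give the 1R keto aldehyde; if the sense proves opposite, its cupreine-derived pseudoenantiomer is used and nothing else changes.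

**Route**

Step 1
Reactants: 1 dimedone (5,5-dimethylcyclohexane-1,3-dione)
Product: 2 5,5-dimethyl-3-(2-methylpropoxy)cyclohex-2-en-1-one
Conditions: i-BuOH (3 equiv), TsOH·H2O (2 mol %), toluene, reflux, Dean–Stark
Reagents that add atoms: 2-methylpropan-1-ol, CC(C)CO
Why: Acid-catalysed enol etherification of the 1,3-dione (vinylogous ester formation) driven by azeotropic removal of water; it leaves C6 as the only kinetically enolisable α-carbon and creates no stereocentre.

Step 2
Reactants: 2 5,5-dimethyl-3-(2-methylpropoxy)cyclohex-2-en-1-one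
Product: 3 6,6-dimethyl-4-(2-methylpropoxy)-2-oxocyclohex-3-ene-1-carbaldehyde (present as its hydroxymethylene enol)
Conditions: LiN(i-Pr)2 (1.2 equiv), THF, −78 °C; HCO2Et (3 equiv), −78 °C → rt; aq. HCl to pH 4, 0 °C
Reagents that add atoms: ethyl formate, CCOC=O
Why: Kinetic α′-deprotonation at C6 followed by a crossed Claisen condensation with the non-enolisable formate ester, pulled forward by formation of the stabilised β-keto aldehyde enolate; the small formyl group is tolerated next to the CMe2 carbon and no lasting stereocentre is formed.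

Step 3
Reactants: 3 6,6-dimethyl-4-(2-methylpropoxy)-2-oxocyclohex-3-ene-1-carbaldehyde; 4 methyl vinyl ketone (but-3-en-2-one)
Product: 5 (1R)-6,6-dimethyl-4-(2-methylpropoxy)-2-oxo-1-(3-oxobutyl)cyclohex-3-ene-1-carbaldehyde
Conditions: 4 (2 equiv), 9-O-benzylcupreidine (10 mol %), CH2Cl2, −20 °C
Reagents that add atoms: none
Why: Intermolecular Michael addition under bifunctional cinchona catalysis: the quinuclidine deprotonates the acidic hydroxymethylene ketone, the 6′-OH activates 4, and the ion-paired enolate, whose two faces are flanked by very different groups (C=O versus CMe2), adds through C6 on one face to form the C6–C11 bond and the quaternary stereocentre (1R); any minor enantiomer becomes a separable diastereomer after step 7.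

Step 4
Reactants: 5 (1R)-6,6-dimethyl-4-(2-methylpropoxy)-2-oxo-1-(3-oxobutyl)cyclohex-3-ene-1-carbaldehyde
Product: 7 (6S)-5,5-dimethyl-3-(2-methylpropoxy)spiro[5.5]undeca-2,7-diene-1,9-dione, via aldol ketol 6 (not isolated)
Conditions: pyrrolidine (0.3 equiv), AcOH (0.3 equiv), toluene, 4 Å molecular sieves, 60 °C
Reagents that add atoms: none
Why: Amine/acid-catalysed intramolecular aldol condensation that closes ring B: the methyl-ketone enamine attacks the non-enolisable aldehyde, far more electrophilic than the hindered vinylogous-ester carbonyl, and dehydration of ketol 6 gives the conjugated enone, the quaternary centre being untouched (its descriptor changes from R to S only through CIP ranking).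

Step 5
Reactants: 7 (6S)-5,5-dimethyl-3-(2-methylpropoxy)spiro[5.5]undeca-2,7-diene-1,9-dione
Product: 8 (6S,9Z)-9-(bromomethylidene)-5,5-dimethyl-3-(2-methylpropoxy)spiro[5.5]undeca-2,7-dien-1-one
Conditions: BrCH2PPh3Br (2.5 equiv), NaN(SiMe3)2 (2.4 equiv), THF, −78 °C; then 7, −78 → 0 °C; chromatography on AgNO3-doped SiO2
Reagents that add atoms: (bromomethyl)triphenylphosphonium bromide, BrC[P+](c1ccccc1)(c1ccccc1)c1ccccc1.[Br-]
Why: Wittig olefination with Ph3P=CHBr, which reacts only at the ring B enone carbonyl because the C1 carbonyl is a hindered vinylogous ester; the reaction is not geometry-selective, so the 9Z isomer (Br syn to C8) is isolated from the accompanying 9E isomer by chromatography.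

Step 6
Reactants: 8 (6S,9Z)-9-(bromomethylidene)-5,5-dimethyl-3-(2-methylpropoxy)spiro[5.5]undeca-2,7-dien-1-one
Product: 10 (6S,9Z)-9-(bromomethylidene)-1,5,5-trimethylspiro[5.5]undeca-1,7-dien-3-one, via tertiary carbinol 9 (not isolated)
Conditions: MeLi (3 equiv), CeCl3 (3 equiv), THF, −78 → 0 °C; then 1 M aq. HCl, THF, rt
Reagents that add atoms: methyllithium, [Li]C; water, O
Why: Stork–Danheiser sequence: non-basic MeCeCl2 adds 1,2 to the hindered vinylogous-ester carbonyl without touching the vinyl bromide, and acid hydrolysis of the enol ether with loss of water from carbinol 9 transposes the carbonyl to C3 and leaves the methyl on C1; no new stereocentre remains.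

Step 7
Reactants: 10 (6S,9Z)-9-(bromomethylidene)-1,5,5-trimethylspiro[5.5]undeca-1,7-dien-3-one
Product: 11 (3S,6S,9Z)-9-(bromomethylidene)-1,5,5-trimethylspiro[5.5]undeca-1,7-dien-3-ol
Conditions: (R)-2-methyl-CBS-oxazaborolidine (20 mol %), catecholborane (1.8 equiv), toluene, −78 → −40 °C; aqueous work-up
Reagents that add atoms: none
Why: Corey–Bakshi–Shibata reduction: catalyst-controlled hydride delivery, with the alkenyl arm acting as the large group as in simple cyclohexenones, gives the 3S allylic alcohol regardless of the remote spiro centre, and catecholborane at low temperature does not hydroborate the diene.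

Step 8
Reactants: 11 (3S,6S,9Z)-9-(bromomethylidene)-1,5,5-trimethylspiro[5.5]undeca-1,7-dien-3-ol
Product: 12 (1R,2S,3S,6S,9Z)-9-(bromomethylidene)-1,2-epoxy-1,5,5-trimethylspiro[5.5]undec-7-en-3-ol
Conditions: VO(acac)2 (5 mol %), t-BuOOH (1.5 equiv, decane solution), CH2Cl2, 0 °C → rt
Reagents that add atoms: tert-butyl hydroperoxide, CC(C)(C)OO
Why: VO(acac)2-catalysed hydroxyl-directed epoxidation (Sharpless–Michaelson): the allylic vanadate delivers oxygen to the C1=C2 face syn to the C3 hydroxyl, which places the C1 oxygen on the C11 side of ring A (1R,2S) and leaves the undirected bromodiene untouched.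

Step 9
Reactants: 12 (1R,2S,3S,6S,9Z)-9-(bromomethylidene)-1,2-epoxy-1,5,5-trimethylspiro[5.5]undec-7-en-3-ol
Product: 13 (1S,3S,6S,9Z)-9-(bromomethylidene)-1,5,5-trimethylspiro[5.5]undec-7-ene-1,3-diol
Conditions: LiEt3BH (3 equiv), THF, 0 °C → rt; H2O quench
Reagents that add atoms: none
Why: SN2 hydride opening of the trisubstituted epoxide at the secondary carbon C2 (C1 is fully substituted and neopentyl) gives the tertiary alcohol with retention at C1 and hence the cis-1,3-diol; the cis epoxy alcohol cannot undergo Payne rearrangement and the borohydride does not reduce vinyl bromides.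

Step 10
Reactants: 13 (1S,3S,6S,9Z)-9-(bromomethylidene)-1,5,5-trimethylspiro[5.5]undec-7-ene-1,3-diol
Product: 15 (1S,3R,6S,9Z)-3-bromo-9-(bromomethylidene)-1,5,5-trimethylspiro[5.5]undec-7-en-1-ol (target), via secondary triflate 14 (not isolated)
Conditions: Tf2O (1.1 equiv), pyridine (3 equiv), CH2Cl2, −40 °C; then n-Bu4NBr (5 equiv), −40 °C → rt
Reagents that add atoms: tetrabutylammonium bromide, CCCC[N+](CCCC)(CCCC)CCCC.[Br-]; trifluoromethanesulfonic anhydride, O=S(=O)(OS(=O)(=O)C(F)(F)F)C(F)(F)F (its atoms stay only in 14)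
Why: Chemoselective triflation of the secondary hydroxyl and SN2 displacement by bromide with inversion (3S carbinol to 3R bromide); the hindered tertiary hydroxyl neither reacts nor participates because it is cis, and the equatorial bromide formed is also the thermodynamically favoured C3 epimer under bromide exchange.

**Compound list**
1 | dimedone (5,5-dimethylcyclohexane-1,3-dione) | CC1(C)CC(=O)CC(=O)C1 | starting material
2 | 5,5-dimethyl-3-(2-methylpropoxy)cyclohex-2-en-1-one | CC(C)COC1=CC(=O)CC(C)(C)C1 | intermediate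
3 | 6,6-dimethyl-4-(2-methylpropoxy)-2-oxocyclohex-3-ene-1-carbaldehyde (hydroxymethylene enol tautomer predominates) | CC(C)COC1=CC(=O)C(C=O)C(C)(C)C1 | intermediate
4 | methyl vinyl ketone (but-3-en-2-one) | CC(=O)C=C | starting material
5 | (1R)-6,6-dimethyl-4-(2-methylpropoxy)-2-oxo-1-(3-oxobutyl)cyclohex-3-ene-1-carbaldehyde | CC1(C)CC(OCC(C)C)=CC(=O)[C@@]1(CCC(C)=O)C=O | intermediate
6 | (6R)-7-hydroxy-5,5-dimethyl-3-(2-methylpropoxy)spiro[5.5]undec-2-ene-1,9-dione (C7 epimers) | CC1(C)CC(OCC(C)C)=CC(=O)[C@@]12C(O)CC(=O)CC2 | intermediate (not isolated)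
7 | (6S)-5,5-dimethyl-3-(2-methylpropoxy)spiro[5.5]undeca-2,7-diene-1,9-dione | CC1(C)CC(OCC(C)C)=CC(=O)[C@@]12C=CC(=O)CC2 | intermediate
8 | (6S,9Z)-9-(bromomethylidene)-5,5-dimethyl-3-(2-methylpropoxy)spiro[5.5]undeca-2,7-dien-1-one | CC1(C)CC(OCC(C)C)=CC(=O)[C@@]12C=C/C(=C\Br)CC2 | intermediate
9 | (6S,9Z)-9-(bromomethylidene)-1,5,5-trimethyl-3-(2-methylpropoxy)spiro[5.5]undeca-2,7-dien-1-ol (C1 epimers) | CC1(C)CC(OCC(C)C)=CC(C)(O)[C@@]12C=C/C(=C\Br)CC2 | intermediate (not isolated)
10 | (6S,9Z)-9-(bromomethylidene)-1,5,5-trimethylspiro[5.5]undeca-1,7-dien-3-one | CC1(C)CC(=O)C=C(C)[C@@]12C=C/C(=C\Br)CC2 | intermediate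
11 | (3S,6S,9Z)-9-(bromomethylidene)-1,5,5-trimethylspiro[5.5]undeca-1,7-dien-3-ol | CC1(C)C[C@H](O)C=C(C)[C@@]12C=C/C(=C\Br)CC2 | intermediate
12 | (1R,2S,3S,6S,9Z)-9-(bromomethylidene)-1,2-epoxy-1,5,5-trimethylspiro[5.5]undec-7-en-3-ol | CC1(C)C[C@H](O)[C@@H]3O[C@]3(C)[C@@]12C=C/C(=C\Br)CC2 | intermediate
13 | (1S,3S,6S,9Z)-9-(bromomethylidene)-1,5,5-trimethylspiro[5.5]undec-7-ene-1,3-diol | CC1(C)C[C@H](O)C[C@](C)(O)[C@@]12C=C/C(=C\Br)CC2 | intermediate
14 | (1S,3S,6S,9Z)-9-(bromomethylidene)-1-hydroxy-1,5,5-trimethylspiro[5.5]undec-7-en-3-yl trifluoromethanesulfonate | CC1(C)C[C@H](OS(=O)(=O)C(F)(F)F)C[C@](C)(O)[C@@]12C=C/C(=C\Br)CC2 | intermediate (not isolated)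
15 | (1S,3R,6S,9Z)-3-bromo-9-(bromomethylidene)-1,5,5-trimethylspiro[5.5]undec-7-en-1-ol | CC1(C)C[C@@H](Br)C[C@](C)(O)[C@@]12C=C/C(=C\Br)CC2 | target

**Step count and risks**
Total steps: 10. Longest linear sequence: 10 steps (1 → 15); compound 4 enters at step 3.

Step 3 is the most uncertain step. The donor is a hindered α-formyl ketone with no direct precedent in this catalysis, so ee, rate and even the sense of induction must be established by experiment. The fallback sets out from 3 and comes back at 5, and replaces catalyst control by a covalently bound auxiliary. Compound 3 is condensed with D-valine diethylamide (toluene, 4 Å molecular sieves, rt) to the Z-enaminone F1. Addition of 4 in acetone at rt with Cu(OAc)2·H2O (5 mol %) goes through a Cu(OAc)2-derived azadienolate chelate that shields one face and gives the aldimine F2. Hydrolysis with pH 4.5 acetate buffer in THF releases 5 and the recoverable auxiliary; the L-auxiliary is used if the sense is opposite.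

Step 5 is the second risk. The Wittig reaction has no built-in preference for the Z geometry, so up to half of the material may be the E isomer. The fallback sets out from 7 and comes back at 8, and separates C=C formation from C–Br formation. Boron-Wittig olefination of 7 with lithiated CH2(Bpin)2 (lithium 2,2,6,6-tetramethylpiperidide, THF, −78 °C → rt) gives two configurationally robust products, the 9Z alkenyl boronate F3 and the 9E alkenyl boronate F4. They are separated, and F4 is re-equilibrated photochemically (365 nm, thioxanthone) and recycled. Stereoretentive bromodeboronation of F3 with CuBr2 (aqueous THF/i-BuOH, 60 °C) gives 8.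

Step 10 is the third risk. E2 elimination of the axial secondary triflate, which sits syn to the tertiary hydroxyl and a C5 methyl, can compete with substitution. The fallback sets out from 12 and comes back at 15, and reverses the order of substitution and epoxide opening. Compound 12 is triflated (Tf2O, pyridine, CH2Cl2, −40 °C) to the epoxy triflate F5, which is displaced with n-Bu4NBr to the bromo epoxide F6. This inversion at C3 takes place in a half-chair that has no syn-axial tertiary hydroxyl and has β-hydrogens on one side only. The epoxide is then opened at C2 with LiAlH4 (Et2O, −20 → 0 °C), which reduces a trisubstituted epoxide faster than a shielded secondary cyclohexyl bromide, to give 15.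

**Further compounds**
F1 | step 3 | (2R)-N,N-diethyl-3-methyl-2-({(Z)-[6,6-dimethyl-4-(2-methylpropoxy)-2-oxocyclohex-3-en-1-ylidene]methyl}amino)butanamide | CC(C)[C@@H](N/C=C1\C(=O)C=C(OCC(C)C)CC1(C)C)C(=O)N(CC)CC
F2 | step 3 | (2R)-N,N-diethyl-2-({[(1R)-6,6-dimethyl-4-(2-methylpropoxy)-2-oxo-1-(3-oxobutyl)cyclohex-3-en-1-yl]methylidene}amino)-3-methylbutanamide | CC(C)[C@@H](N=C[C@]1(CCC(C)=O)C(=O)C=C(OCC(C)C)CC1(C)C)C(=O)N(CC)CC
F3 | step 5 | (6S,9Z)-5,5-dimethyl-3-(2-methylpropoxy)-9-[(4,4,5,5-tetramethyl-1,3,2-dioxaborolan-2-yl)methylidene]spiro[5.5]undeca-2,7-dien-1-one | CC1(C)CC(OCC(C)C)=CC(=O)[C@@]12C=C/C(=C\B3OC(C)(C)C(C)(C)O3)CC2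
F4 | step 5 | (6S,9E)-5,5-dimethyl-3-(2-methylpropoxy)-9-[(4,4,5,5-tetramethyl-1,3,2-dioxaborolan-2-yl)methylidene]spiro[5.5]undeca-2,7-dien-1-one | CC1(C)CC(OCC(C)C)=CC(=O)[C@@]12C=C/C(=C/B3OC(C)(C)C(C)(C)O3)CC2
F5 | step 10 | (1R,2S,3S,6S,9Z)-9-(bromomethylidene)-1,2-epoxy-1,5,5-trimethylspiro[5.5]undec-7-en-3-yl trifluoromethanesulfonate | CC1(C)C[C@H](OS(=O)(=O)C(F)(F)F)[C@@H]3O[C@]3(C)[C@@]12C=C/C(=C\Br)CC2
F6 | step 10 | (1R,2R,3R,6S,9Z)-3-bromo-9-(bromomethylidene)-1,2-epoxy-1,5,5-trimethylspiro[5.5]undec-7-ene | CC1(C)C[C@@H](Br)[C@@H]3O[C@]3(C)[C@@]12C=C/C(=C\Br)CC2
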